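**Retrosynthetic overview**
1. Target ⇐ oxidation of a (Z)-propenyl carbinol, made by chemoselective Nozaki–Hiyama–Kishi addition to a C2 aldehyde. The α-methylene-γ-lactone (last ring formed) ⇐ intramolecular Michael/Horner–Wadsworth–Emmons reaction of a C6 phosphonoacetate on a cycloheptenone.
2. Cycloheptenone ⇐ Saegusa–Ito oxidation of a regiodefined silyl enol ether. The trans C1-hydroxy/C5-isovalerate pair ⇐ hydroxyl-directed epoxidation of a 2-(hydroxymethyl)cycloheptenol and titanium-mediated opening with 3-methylbutanoic acid.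
3. Seven-membered ring (first ring formed, sets C10 and C6) ⇐ proposed enantioselective formal [4+3] reaction (cyclopropanation, cyclopropane epimerisation, Cope rearrangement) of a 4-benzoyloxyvinyl diazoacetate with the (Z)-silyl dienol ether of ethyl vinyl ketone.
4. Ring order: cycloheptadiene, then a temporary dioxolane protecting ring, then the lactone.

Assumption and convention: (Z)-1-bromoprop-1-ene and Rh2(S-DOSP)4 are taken as purchasable. Atoms carry the labels of the target skeleton: ring C1 (carbinol), C5, C6, C7, C8, C9 (ketone), C10 (CHMe); C2 is the exocyclic carbon on C1; C11–C13 are the lactone carbons. α is the ring face that carries the C10 methyl group, β the other face. Absolute configurations are those of the SMILES strings.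

Step 1
Reactants: 1 pent-1-en-3-one (ethyl vinyl ketone)
Product: 2 (Z)-triisopropyl(penta-1,3-dien-3-yloxy)silane
Conditions: TIPSOTf, Et3N, CH2Cl2, 0 °C
Reagents that add atoms: triisopropylsilyl trifluoromethanesulfonate (CC(C)[Si](C(C)C)(C(C)C)OS(=O)(=O)C(F)(F)F)
Why: Soft enolisation with a silyl triflate and an amine (silyl enol ether formation) gives the cross-conjugated 2-silyloxydiene with the methyl group cis to oxygen (Z), the geometry that minimises allylic strain.

Step 2
Reactants: 3 allyl benzoate
Product: 4 2-oxoethyl benzoate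
Conditions: O3, CH2Cl2, −78 °C; then Me2S
Reagents that add atoms: ozone (O=[O+][O-])
Why: Ozonolysis with reductive work-up cleaves the terminal alkene to the aldehyde and leaves the benzoate untouched.

Step 3
Reactants: 4 2-oxoethyl benzoate; 5 ethyl diazoacetate
Product: 6 ethyl 4-(benzoyloxy)-2-diazo-3-hydroxybutanoate (racemic)
Conditions: DBU (10 mol %), MeCN, 0 °C → rt
Reagents that add atoms: none
Why: Base-catalysed aldol-type addition of the acidic diazoacetate C–H to the aldehyde gives the β-hydroxy-α-diazo ester; the carbinol centre is removed in the next step.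

Step 4
Reactants: 6 ethyl 4-(benzoyloxy)-2-diazo-3-hydroxybutanoate
Product: 7 ethyl (E)-4-(benzoyloxy)-2-diazobut-3-enoate
Conditions: POCl3, Et3N, CH2Cl2, 0 °C
Reagents that add atoms: none
Why: Phosphorylation of the carbinol and E2 elimination towards the only β-hydrogens (dehydration) gives the conjugated vinyl diazo ester, with the E enol benzoate favoured by conjugation and sterics.

Step 5
Reactants: 2 (Z)-triisopropyl(penta-1,3-dien-3-yloxy)silane; 7 ethyl (E)-4-(benzoyloxy)-2-diazobut-3-enoate
Product: 10 ethyl (3R,7R)-3-(benzoyloxy)-7-methyl-6-(triisopropylsilyloxy)cyclohepta-1,5-diene-1-carboxylate, via trans-divinylcyclopropane 8 (not isolated), via cis-divinylcyclopropane 9 (not isolated)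
Conditions: Rh2(S-DOSP)4 [dirhodium tetrakis((S)-N-(4-dodecylphenylsulfonyl)prolinate)] (1 mol %), 7 added over 2 h to 2 (3 equiv), hexanes/toluene, −40 °C → 25 °C; then 60 °C, 2 h
Reagents that add atoms: none
Why: Proposed new method: an enantioselective formal [4+3] cycloaddition of a 4-acyloxyvinyl diazoacetate with a trisubstituted (Z)-2-silyloxydiene, in which the electrophilic donor/acceptor divalent rhodium vinylcarbenoid from 7 is attacked by the methyl-bearing enol carbon of 2 (C10, far more nucleophilic than the unactivated vinyl group) and closes stereospecifically to the siloxy/ester push–pull cyclopropane 8, the chiral prolinate catalyst fixing the enol-ether face and hence C10 (the S catalyst is chosen by extension of the known facial model for this catalyst in styrene cyclopropanation); 8 has its vinyl groups trans and cannot undergo the Cope rearrangement, but its C1–C9 bond lies between donor (OSi, vinyl) and acceptor (ester, acyloxyvinyl) groups and opens reversibly on gentle warming, epimerising C1 to the cis-divinyl isomer 9, which is drained irreversibly through the boat Cope transition state in which the E-benzoyloxy terminus and the methyl group (trans to both vinyl groups) finish cis, so C6 is set relative to C10; the substituted vinyl terminus of 7 suppresses vinylogous attack; the closest known reaction type is the tandem cyclopropanation/Cope rearrangement of vinyldiazoacetates with dienes under dirhodium prolinate catalysis.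

Step 6
Reactants: 10 ethyl (3R,7R)-3-(benzoyloxy)-7-methyl-6-(triisopropylsilyloxy)cyclohepta-1,5-diene-1-carboxylate
Product: 11 [6α-hydroxy-10α-methyl-9-(triisopropylsilyloxy)cyclohepta-1(5),8-dien-1-yl]methanol
Conditions: iBu2AlH (5 equiv), CH2Cl2, −78 °C; aq. potassium sodium tartrate
Reagents that add atoms: none
Why: Hydride 1,2-reduction of the conjugated ester to the allylic alcohol and reductive cleavage of the benzoate occur in one operation, while the silyl enol ether keeps C9 masked and no stereocentre is touched.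

Step 7
Reactants: 11 [6α-hydroxy-10α-methyl-9-(triisopropylsilyloxy)cyclohepta-1(5),8-dien-1-yl]methanol
Product: 12 1α,5α-epoxy-1β-(hydroxymethyl)-10α-methyl-9-(triisopropylsilyloxy)cyclohept-8-en-6α-ol
Conditions: VO(acac)2 (5 mol %), t-BuOOH, CH2Cl2, 0 °C → rt
Reagents that add atoms: tert-butyl hydroperoxide (CC(C)(C)OO)
Why: Vanadium-catalysed hydroxyl-directed epoxidation: the C1=C5 alkene is allylic to both hydroxyls and the ring 6α-hydroxyl delivers oxygen cis to itself (the rule for cyclohept-2-enols), which sets C1; the non-directed enol ether is spared.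

Step 8
Reactants: 12 1α,5α-epoxy-1β-(hydroxymethyl)-10α-methyl-9-(triisopropylsilyloxy)cyclohept-8-en-6α-ol
Product: 13 1α,6α-dihydroxy-1β-(hydroxymethyl)-10α-methyl-9-(triisopropylsilyloxy)cyclohept-8-en-5β-yl 3-methylbutanoate
Conditions: 3-methylbutanoic acid (3 equiv), Ti(OiPr)4 (1.5 equiv), CH2Cl2, rt
Reagents that add atoms: 3-methylbutanoic acid (CC(C)CC(=O)O)
Why: Titanium-mediated regioselective opening of a 2,3-epoxy alcohol: chelation through the C2 hydroxyl and the epoxide oxygen directs SN2 attack of the carboxylate at secondary C5 with inversion (quaternary C1 cannot be attacked), giving the 5β-ester trans to the 1α-hydroxyl.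

Step 9
Reactants: 13 1α,6α-dihydroxy-1β-(hydroxymethyl)-10α-methyl-9-(triisopropylsilyloxy)cyclohept-8-en-5β-yl 3-methylbutanoate
Product: 14 1α,2-O-isopropylidene derivative of 13 (spiro dioxolane on C1 and C2; 6α-hydroxyl free)
Conditions: 2-methoxypropene (1.5 equiv), PPTS (5 mol %), CH2Cl2, 0 °C; Et3N quench
Reagents that add atoms: 2-methoxypropene (COC(C)=C)
Why: Acid-catalysed ketal exchange closes the primary/tertiary 1,2-diol to the five-membered dioxolane, which frees only the 6α-hydroxyl for acylation and masks the tertiary alcohol against transannular oxa-Michael and retro-aldol reactions later.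

Step 10
Reactants: 14 1α,2-O-isopropylidene derivative of 13
Product: 15 6α-O-[(diethoxyphosphoryl)acetyl] derivative of 14
Conditions: (EtO)2P(O)CH2CO2H, DCC, DMAP (cat.), CH2Cl2, 0 °C → rt
Reagents that add atoms: diethylphosphonoacetic acid (CCOP(=O)(CC(=O)O)OCC)
Why: Steglich esterification of the only free hydroxyl.

Step 11
Reactants: 15 6α-O-[(diethoxyphosphoryl)acetyl] derivative of 14
Product: 16 6α-[(diethoxyphosphoryl)acetoxy]-1α,2-(isopropylidenedioxy)-10α-methyl-5β-(3-methylbutanoyloxy)cyclohept-7-en-9-one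
Conditions: Pd(OAc)2 (1.2 equiv), MeCN/DMSO, 40 °C
Reagents that add atoms: none
Why: Saegusa–Ito oxidation: silicon-to-palladium exchange gives the divalent palladium enolate at C8 and β-hydride elimination of H7 gives the C7=C8 enone, regiospecifically because the Cope step fixed the enol ether towards C8.

Step 12
Reactants: 16 6α-[(diethoxyphosphoryl)acetoxy]-1α,2-(isopropylidenedioxy)-10α-methyl-5β-(3-methylbutanoyloxy)cyclohept-7-en-9-one
Product: 18 cis-fused α-methylene lactone acetonide (C6–O and C7–C11 both α), via phosphono lactone 17 (not isolated)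
Conditions: Cs2CO3, MeCN, 0 °C; then 37 % aq CH2O, rt
Reagents that add atoms: formaldehyde (C=O)
Why: Intramolecular Michael addition of the phosphonoacetate carbanion (5-exo-trig) delivers C11 to C7 on the α-face imposed by the C6–O tether (cis-fused lactone, sets C7), and Horner–Wadsworth–Emmons olefination of the resulting phosphonate with formaldehyde installs the exocyclic methylene.

Step 13
Reactants: 18 cis-fused α-methylene lactone acetonide
Product: 19 α-methylene lactone diol (1α-hydroxy-1β-hydroxymethyl)
Conditions: CF3CO2H/H2O (9:1), CH2Cl2, 0 °C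
Reagents that add atoms: none
Why: Acid hydrolysis of the isopropylidene ketal; the esters, the lactone and the ketone tolerate cold aqueous acid.

Step 14
Reactants: 19 α-methylene lactone diol
Product: 20 α-hydroxy aldehyde (C2 = CHO)
Conditions: IBX, DMSO, rt
Reagents that add atoms: none
Why: IBX oxidises the primary alcohol to the aldehyde without glycol cleavage and leaves the tertiary hydroxyl alone; C1 has no α-hydrogen to epimerise.

Step 15
Reactants: 20 α-hydroxy aldehyde; 21 (Z)-1-bromoprop-1-ene
Product: 22 (Z)-propenyl carbinol (mixture of C2 epimers)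
Conditions: CrCl2 (6 equiv), NiCl2 (2 mol %), DMF, rt
Reagents that add atoms: none
Why: Nozaki–Hiyama–Kishi coupling: nickel inserts into the alkenyl bromide with retention, and the alkenyl trivalent chromium species adds to the aldehyde only, in the presence of the ketone, esters and α-methylene lactone; both C2 epimers converge in the next step.

Step 16
Reactants: 22 (Z)-propenyl carbinol
Product: 23 (3aS,6R,7S,8S,8aR)-7-[(2Z)-but-2-enoyl]-7-hydroxy-6-methyl-3-methylidene-2,5-dioxooctahydro-2H-cyclohepta[b]furan-8-yl 3-methylbutanoate (target)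
Conditions: IBX, DMSO, rt
Reagents that add atoms: none
Why: IBX oxidation of the secondary allylic alcohol under neutral conditions gives the α-hydroxy (Z)-enone without alkene isomerisation, glycol cleavage or oxidation of the tertiary alcohol.

**Compound list**
1 | pent-1-en-3-one | CCC(=O)C=C | starting material
2 | (Z)-triisopropyl(penta-1,3-dien-3-yloxy)silane | C/C=C(\O[Si](C(C)C)(C(C)C)C(C)C)C=C | intermediate
3 | allyl benzoate | C=CCOC(=O)c1ccccc1 | starting material
4 | 2-oxoethyl benzoate | O=CCOC(=O)c1ccccc1 | intermediate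
5 | ethyl diazoacetate | CCOC(=O)C=[N+]=[N-] | starting material
6 | ethyl 4-(benzoyloxy)-2-diazo-3-hydroxybutanoate (racemic) | CCOC(=O)C(=[N+]=[N-])C(O)COC(=O)c1ccccc1 | intermediate
7 | ethyl (E)-4-(benzoyloxy)-2-diazobut-3-enoate | CCOC(=O)C(=[N+]=[N-])/C=C/OC(=O)c1ccccc1 | intermediate
8 | ethyl 1-[(E)-2-(benzoyloxy)ethenyl]-2-ethenyl-3-methyl-2-(triisopropylsilyloxy)cyclopropane-1-carboxylate, acyloxyvinyl group cis to OSi and methyl (trans-divinyl) | CCOC(=O)[C@@]1(/C=C/OC(=O)c2ccccc2)[C@@](O[Si](C(C)C)(C(C)C)C(C)C)(C=C)[C@@H]1C | intermediate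
9 | C1 epimer of 8, the two ethenyl groups cis and both trans to methyl (cis-divinyl) | CCOC(=O)[C@]1(/C=C/OC(=O)c2ccccc2)[C@@](O[Si](C(C)C)(C(C)C)C(C)C)(C=C)[C@@H]1C | intermediate
10 | ethyl (3R,7R)-3-(benzoyloxy)-7-methyl-6-(triisopropylsilyloxy)cyclohepta-1,5-diene-1-carboxylate (6α-OBz and 10α-Me cis) | CCOC(=O)C1=C[C@H](OC(=O)c2ccccc2)CC=C(O[Si](C(C)C)(C(C)C)C(C)C)[C@@H]1C | intermediate
11 | [6α-hydroxy-10α-methyl-9-(triisopropylsilyloxy)cyclohepta-1(5),8-dien-1-yl]methanol | OCC1=C[C@H](O)CC=C(O[Si](C(C)C)(C(C)C)C(C)C)[C@@H]1C | intermediate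
12 | 1α,5α-epoxy-1β-(hydroxymethyl)-10α-methyl-9-(triisopropylsilyloxy)cyclohept-8-en-6α-ol | OC[C@@]12O[C@@H]1[C@H](O)CC=C(O[Si](C(C)C)(C(C)C)C(C)C)[C@@H]2C | intermediate
13 | 1α,6α-dihydroxy-1β-(hydroxymethyl)-10α-methyl-9-(triisopropylsilyloxy)cyclohept-8-en-5β-yl 3-methylbutanoate | OC[C@@]1(O)[C@@H](OC(=O)CC(C)C)[C@H](O)CC=C(O[Si](C(C)C)(C(C)C)C(C)C)[C@@H]1C | intermediate
14 | 1α,2-O-isopropylidene derivative of 13 (spiro dioxolane; 6α-OH free) | CC1(C)OC[C@@]2(O1)[C@@H](OC(=O)CC(C)C)[C@H](O)CC=C(O[Si](C(C)C)(C(C)C)C(C)C)[C@@H]2C | intermediate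
15 | 6α-O-[(diethoxyphosphoryl)acetyl] derivative of 14 | CC1(C)OC[C@@]2(O1)[C@@H](OC(=O)CC(C)C)[C@H](OC(=O)CP(=O)(OCC)OCC)CC=C(O[Si](C(C)C)(C(C)C)C(C)C)[C@@H]2C | intermediate
16 | 6α-[(diethoxyphosphoryl)acetoxy]-1α,2-(isopropylidenedioxy)-10α-methyl-5β-(3-methylbutanoyloxy)cyclohept-7-en-9-one | CC1(C)OC[C@@]2(O1)[C@@H](OC(=O)CC(C)C)[C@H](OC(=O)CP(=O)(OCC)OCC)C=CC(=O)[C@@H]2C | intermediate
17 | cis-fused α-(diethoxyphosphoryl) γ-lactone (C6–O and C7–C11 α; epimers at C11) | CC1(C)OC[C@@]2(O1)[C@@H](OC(=O)CC(C)C)[C@@H]3OC(=O)C(P(=O)(OCC)OCC)[C@@H]3CC(=O)[C@@H]2C | intermediate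
18 | cis-fused α-methylene γ-lactone with the C1/C2 acetonide | CC1(C)OC[C@@]2(O1)[C@@H](OC(=O)CC(C)C)[C@@H]3OC(=O)C(=C)[C@@H]3CC(=O)[C@@H]2C | intermediate
19 | α-methylene lactone diol (1α-OH, 1β-CH2OH, 5β-isovalerate, 10α-Me, 9-ketone) | OC[C@@]1(O)[C@@H](OC(=O)CC(C)C)[C@@H]2OC(=O)C(=C)[C@@H]2CC(=O)[C@@H]1C | intermediate
20 | α-hydroxy aldehyde (C2 = CHO) | O=C[C@@]1(O)[C@@H](OC(=O)CC(C)C)[C@@H]2OC(=O)C(=C)[C@@H]2CC(=O)[C@@H]1C | intermediate
21 | (Z)-1-bromoprop-1-ene | C/C=C\Br | starting material
22 | (Z)-propenyl carbinol at C2 (both C2 epimers) | C/C=C\C(O)[C@@]1(O)[C@@H](OC(=O)CC(C)C)[C@@H]2OC(=O)C(=C)[C@@H]2CC(=O)[C@@H]1C | intermediate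
23 | (3aS,6R,7S,8S,8aR)-7-[(2Z)-but-2-enoyl]-7-hydroxy-6-methyl-3-methylidene-2,5-dioxooctahydro-2H-cyclohepta[b]furan-8-yl 3-methylbutanoate | C=C1C(=O)O[C@@H]2[C@H]1CC(=O)[C@H](C)[C@@](O)(C(=O)/C=C\C)[C@H]2OC(=O)CC(C)C | target

**Totals**
Total steps: 16. Longest linear sequence: 15 steps (3 → 23 through steps 2 to 16; step 1 is the side branch).

**Three steps most likely to fail**

Step 5 (the proposed new reaction). The carbenoid may attack the vinyl group of 2 and give the regioisomeric cycloheptadiene. It may also give [3+2] or vinylogous products, the trans cyclopropane 8 may fail to funnel through 9, or the ee may be modest. The fallback uses known chemistry, sets out from 2 (together with 5 and 4) and comes back at 10. Copper-catalysed asymmetric cyclopropanation of the silyl enol ether double bond of 2 with ethyl diazoacetate 5 (CuOTf, tert-butyl bis(oxazoline) ligand, CH2Cl2) gives ethyl 3-methyl-2-(triisopropylsilyloxy)-2-vinylcyclopropane-1-carboxylate F1, with methyl cis to OSi and both epimers at the ester carbon. Deprotonation of F1 with LiN(iPr)2 in THF at −78 °C and aldol addition of the cyclopropyl ester enolate to aldehyde 4, the electrophile entering anti to the silyloxy group, gives the β-hydroxy ester F2. Mesylation (MsCl, Et3N) gives the mesylate F3, and DBU elimination towards the only β-hydrogens gives the cis-divinylcyclopropane 9, which undergoes the Cope rearrangement on warming to 10.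

Step 12 (Michael/Horner–Wadsworth–Emmons cascade). The γ-acyloxy enone 16 may undergo C10 epimerisation, β-alkoxy elimination or hydroxymethylation of the ketone before the cascade is complete. The fallback sets out from 14 and comes back at 19. Esterification of 14 with mono-tert-butyl malonate (DCC, DMAP) gives the 6α-(tert-butyl malonate) ester F4. Saegusa–Ito oxidation (Pd(OAc)2) gives the malonate enone F5. Intramolecular malonate Michael addition under very mild base (K2CO3 or catalytic DBU) gives the cis-fused α-(tert-butoxycarbonyl) lactone F6. Aqueous CF3CO2H removes the tert-butyl ester and the acetonide together to give the α-carboxy lactone diol F7. Decarboxylative Mannich methylenation (aqueous CH2O, Et2NH, AcOH/NaOAc) gives 19.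

Step 15 (Nozaki–Hiyama–Kishi coupling). The alkenyl bromide may react sluggishly, the Z geometry may erode, or the divalent chromium may reduce the α-methylene lactone. The fallback sets out from 20 and comes back at 22. Zinc-mediated addition of propyne to the aldehyde (Zn(OTf)2, Et3N, toluene), which does not touch the ketone or the lactone, gives the propargylic alcohol F8. Cis-selective semi-hydrogenation (H2, Pd on CaCO3 poisoned with Pb(OAc)2, quinoline, EtOAc, stopped at one equivalent) gives 22.

**Further compounds**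
F1 | step 5 | ethyl 3-methyl-2-(triisopropylsilyloxy)-2-vinylcyclopropane-1-carboxylate (methyl cis to OSi; epimers at the ester carbon) | CCOC(=O)C1[C@@](O[Si](C(C)C)(C(C)C)C(C)C)(C=C)[C@@H]1C
F2 | step 5 | ethyl 1-[2-(benzoyloxy)-1-hydroxyethyl]-2-ethenyl-3-methyl-2-(triisopropylsilyloxy)cyclopropane-1-carboxylate (hydroxyalkyl cis to ethenyl; carbinol epimers) | CCOC(=O)[C@]1(C(O)COC(=O)c2ccccc2)[C@@](O[Si](C(C)C)(C(C)C)C(C)C)(C=C)[C@@H]1C
F3 | step 5 | methanesulfonate of F2 | CCOC(=O)[C@]1(C(OS(C)(=O)=O)COC(=O)c2ccccc2)[C@@](O[Si](C(C)C)(C(C)C)C(C)C)(C=C)[C@@H]1C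
F4 | step 12 | 6α-O-(tert-butyl malonyl) derivative of 14 | CC1(C)OC[C@@]2(O1)[C@@H](OC(=O)CC(C)C)[C@H](OC(=O)CC(=O)OC(C)(C)C)CC=C(O[Si](C(C)C)(C(C)C)C(C)C)[C@@H]2C
F5 | step 12 | cyclohept-7-en-9-one bearing the 6α-(tert-butyl malonate) ester | CC1(C)OC[C@@]2(O1)[C@@H](OC(=O)CC(C)C)[C@H](OC(=O)CC(=O)OC(C)(C)C)C=CC(=O)[C@@H]2C
F6 | step 12 | cis-fused α-(tert-butoxycarbonyl) γ-lactone acetonide (epimers at C11) | CC1(C)OC[C@@]2(O1)[C@@H](OC(=O)CC(C)C)[C@@H]3OC(=O)C(C(=O)OC(C)(C)C)[C@@H]3CC(=O)[C@@H]2C
F7 | step 12 | cis-fused α-carboxy γ-lactone diol (epimers at C11) | OC[C@@]1(O)[C@@H](OC(=O)CC(C)C)[C@@H]2OC(=O)C(C(=O)O)[C@@H]2CC(=O)[C@@H]1C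
F8 | step 15 | but-2-ynyl carbinol at C2 (propargylic alcohol; C2 epimers) | CC#CC(O)[C@@]1(O)[C@@H](OC(=O)CC(C)C)[C@@H]2OC(=O)C(=C)[C@@H]2CC(=O)[C@@H]1C
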